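## Analysis of the target

The target is (2S,3S,5S)-5-methoxy-3-methyl-5-(prop-2-en-1-yl)-2-(3,4,5-trimethoxyphenyl)-2,3-dihydro-1-benzofuran-6(5H)-one (15), in which a 2,3-dihydrofuran ring (O1, C2, C3, C3a, C7a) is fused to a cyclohexa-2,4-dienone (C3a, C4, C5, C6, C7, C7a). The six-membered ring is not aromatic: C5 is a quaternary sp3 carbon carrying methoxy and allyl, C6 is a ketone, and C7=C7a carries O1, so C6=O is a vinylogous ester. Of the three stereocentres, C2 (aryl) and C3 (methyl) are adjacent and trans, while at C5 the allyl group lies on the face of the C3 methyl group and the methoxy group on the face of the aryl group. C5 is separated from C3 by the sp2 carbons C3a and C4, so the two neighbouring centres cannot be expected to direct its formation. The blocked dienone is the sensitive part: acid invites allyl shifts with aromatisation, heat invites [3,3] shifts of the allyl group (to the C6 oxygen or to C3a), and alkoxides at C5 can rearrange; the C2–O1 bond is in addition a benzylic ether of an electron-rich arene. The difficulty is therefore a quaternary stereocentre on a dearomatised, fragile ring, remote from the other two centres. The strategy rests on C2: it is a single carbon, bearing only the trimethoxyphenyl group, between O1 and C3, so the other four ring atoms O1–C7a–C3a–C3 (with the C3 methyl) are the skeleton of an o-quinone methide and C2 can come from an aryl carbene equivalent.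

## Retrosynthetic reasoning

**C5–OMe.** The O–CH3 bond of 15 is cut first, leading to the tertiary ketol 14. No bond to a stereocentre is touched, and the most fragile functionality is completed in the last step. The forward reaction must methylate a hindered hydroxyl without forming an alkoxide and without heat.

**C5–allyl.** Cutting the C5–CH2 bond of 14 leads to the o-quinone 13 and an allyl nucleophile. This is the natural place to cut because the two carbonyls of 13 differ: C6=O is a vinylogous ester through O1, while C5=O is an ordinary enone carbonyl and the more electrophilic. The forward reaction must add 1,2 at C5 only and choose the face of a carbonyl that the substrate hardly differentiates, which calls for a chiral Lewis acid.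

**Oxidation level at C5/C6.** The quinone 13 is the oxidised form of catechol 12, and 12 is carried through the synthesis as the methylenedioxy compound 11. The skeleton is thus assembled on an aromatic ring and dearomatised only at the end. The methylenedioxy ring is inert to base and ylides, makes the phenol ring electron-rich enough for easy quinone methide formation, and can be opened selectively by a boron Lewis acid in the presence of aryl methyl ethers.

**O1–C2 and C2–C3 (key disconnection).** Both bonds to C2 in 11 are cut at once. This gives the o-quinone methide 8 and the benzylic sulfonium ylide 9, which is a carbene equivalent carrying its own leaving group. Cutting here removes the ring and both stereocentres in one step and leaves two fragments of very different size and simple provenance. The forward reaction must add the ylide carbon to the exocyclic carbon of 8, close the ring by displacement of the sulfide, deliver the trans ring and select one face of 8.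

**Precursors of the two reactive partners.** Quinone methide 8 is too reactive to store and is released by base from sulfone 4. Sulfone 4 comes from benzylic alcohol 3, which comes from ketone 2, the C-acetylation product of sesamol 1. Ylide 9 is generated by the same base from sulfonium bromide 7, the product of S-alkylation of dimethyl sulfide 6 with benzyl bromide 5.

## Alternatives that were turned down

**Alternative 1:** The dienone ring itself is dismantled. C6–C7 and C3a–C7a lead back to ethoxyethyne A2 and a vinylketene, and C5–C6 to an electrocyclic closure. In the forward sense, irradiation of a diazo enone causes a Wolff rearrangement; the vinylketene adds A2 in a [2+2] mode, the cyclobutenone opens and the resulting dienylketene closes (6π) to dienone A1, (S)-6-allyl-4-[(1S,2S)-1-(tert-butyldimethylsilyloxy)-1-(3,4,5-trimethoxyphenyl)propan-2-yl]-3-ethoxy-6-methoxycyclohexa-2,4-dien-1-one. The quaternary carbon of A1 blocks tautomerisation to a phenol. The dihydrofuran would then be closed by the freed C2 hydroxyl displacing ethoxide by addition–elimination.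
- For it: the fragile dienone arises directly, no o-quinone is handled, and C2/C3 would come from dependable acyclic stereocontrol. On the absolute configuration of those two centres it is on firmer ground than the chosen key step.
- Against it: C5 is created in the electrocyclisation from a fully substituted enol-ether terminus of fixed geometry, under the influence only of a side-chain stereocentre. Control at C5 is thus no better than in the chosen route and cannot be corrected by a catalyst. The diazo enone needs a long linear sequence, and the annulation is designed to end in a phenol, not to stop at a heteroatom-substituted quaternary dienone.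
- Comparison: the chosen route builds the bicyclic skeleton in one convergent step from short fragments and leaves C5 to a reagent-controlled addition with a simple fallback.

**Alternative 2:** C3–C3a and O1–C2 are cut, pairing an allyl-substituted quinone monoketal with (E)-isoelemicin A4, as in the presumed biogenesis. A chiral Brønsted acid would ionise the ketal, the alkene of A4 would attack the allyl-bearing carbon of the cation, and the carbonyl oxygen would capture the benzylic cation to give A3, (2S,3S,3aR)-3a-allyl-5-methoxy-3-methyl-2-(3,4,5-trimethoxyphenyl)-3,3a-dihydro-1-benzofuran-6(2H)-one. A suprafacial [3,3] shift would then move the allyl group from C3a to C5 on the same face.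
- For it: it is by far the shortest route. It is also stronger than the chosen strategy on one point: C5 is tied to C2/C3 by chirality transfer, so the remote centre needs no control element of its own.
- Against it: the cation–alkene step can partition between the [3+2] mode and a [5+2] mode and between diastereomers at C3a. Counter-anion control of such a delocalised cation reacting with a simple propenylarene is untested. The thermal shift competes with allyl migration to oxygen and aromatisation. Several selectivities are compressed into two steps with no handle on any of them.
- Comparison: the chosen strategy separates the problems. Ring and C2/C3 are set in one step, C5 in another, and each has an independent fallback.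

**Alternative 3:** Only C2–C3 is cut, back to the aryldiazoacetate A6, methyl 2-diazo-2-[6-(3,4,5-trimethoxybenzyloxy)-1,3-benzodioxol-5-yl]acetate. The chiral dirhodium prolinate catalyst Rh2(S-DOSP)4 A7 decomposes A6; the rhodium carbene at C3 inserts into the benzylic C–H bond and closes the ring to ester A5, methyl (2S,3S)-trans-5,6-methylenedioxy-2-(3,4,5-trimethoxyphenyl)-2,3-dihydro-1-benzofuran-3-carboxylate.
- For it: this is established asymmetric catalysis for this ring system. On precedent for enantiocontrol it is stronger than the chosen key step.
- Against it: insertion into a methylene C–H bond tends to give the cis ring, so C3 would have to be epimerised next to the ester. The ester must then be taken down to a methyl group (reduction, activation, second reduction). A6 itself needs O-benzylation, an arylacetate and a diazo transfer. Enantioselectivity of A7 and related catalysts at benzylic methylene groups is not uniformly high. Reaching the stage of 11 would take roughly five or six more steps.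
- Comparison: the chosen strategy delivers the C3 methyl group in its final oxidation state and both ring bonds in one operation. What it gives up is proven enantiocontrol, and the fallback for the key step covers that.

Key step: step 5

Assumption: the sense of induction of the two chiral catalysts cannot be read from the structures with certainty. The cinchonidine- or cinchonine-derived salt (step 5) and the enantiomer of the isopropyl-PyBox ligand (step 8) are each chosen to favour the required face; nothing else changes with that choice.

## Route

**Step 1**
Reactants: 1 sesamol (1,3-benzodioxol-5-ol)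
Product: 2 1-(6-hydroxy-1,3-benzodioxol-5-yl)ethan-1-one
Conditions: AcOH, BF3·OEt2, 90 °C
Reagents that add atoms: acetic acid, CC(=O)O
Why: Friedel–Crafts C-acylation (through the aryl acetate and a Fries-type shift) should go to C6, the free position ortho to the hydroxyl and para to a dioxole oxygen; chelation of the o-hydroxy ketone to boron prevents a second acylation.

**Step 2**
Reactants: 2 1-(6-hydroxy-1,3-benzodioxol-5-yl)ethan-1-one
Product: 3 rac-6-(1-hydroxyethyl)-1,3-benzodioxol-5-ol
Conditions: NaBH4, THF/MeOH, 0 °C; pH 7 buffer
Reagents that add atoms: none
Why: Hydride reduction of an aryl ketone; the cold, neutral work-up keeps the electron-rich o-hydroxybenzylic alcohol from ionising, and the new centre is left racemic because it is planarised in step 5.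

**Step 3**
Reactants: 3 rac-6-(1-hydroxyethyl)-1,3-benzodioxol-5-ol
Product: 4 rac-6-[1-(4-methylbenzenesulfonyl)ethyl]-1,3-benzodioxol-5-ol
Conditions: p-TolSO2Na, HCO2H/H2O, rt
Reagents that add atoms: sodium 4-methylbenzenesulfinate, Cc1ccc(cc1)S(=O)[O-].[Na+]
Why: Acid ionises the benzylic alcohol (SN1 through the protonated quinone methide) and the sulfinate captures the cation at sulfur; the sulfone should crystallise and serves as a storable, base-triggered source of the quinone methide.

**Step 4**
Reactants: 5 3,4,5-trimethoxybenzyl bromide; 6 dimethyl sulfide
Product: 7 dimethyl(3,4,5-trimethoxybenzyl)sulfonium bromide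
Conditions: Me2S (3 equiv), acetone, rt, dark
Reagents that add atoms: none
Why: SN2 S-alkylation of a soft sulfide by a benzylic bromide; precipitation of the salt from acetone should drive the otherwise reversible alkylation to completion.

**Step 5**
Reactants: 4 rac-6-[1-(4-methylbenzenesulfonyl)ethyl]-1,3-benzodioxol-5-ol; 7 dimethyl(3,4,5-trimethoxybenzyl)sulfonium bromide
Product: 11 (2S,3S)-3-methyl-5,6-methylenedioxy-2-(3,4,5-trimethoxyphenyl)-2,3-dihydro-1-benzofuran, via o-quinone methide 8 (not isolated), via sulfonium ylide 9 (not isolated), via sulfonium phenoxide betaine 10 (not isolated)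
Conditions: Cs2CO3 (3 equiv), N-(9-anthracenylmethyl)cinchonidinium or N-(9-anthracenylmethyl)cinchoninium chloride (10 mol%, the pseudoenantiomer giving 3S), CH2Cl2, −20 °C
Reagents that add atoms: none
Why: Proposed new method: Cs2CO3 converts phenol 4 into its phenoxide, which expels the sulfinate (E1cB) to give the (E)-quinone methide 8, and deprotonates 7 to the benzylic ylide 9; the ylide carbon adds to the exocyclic carbon of 8 (C2–C3), restoring the aromatic ring as betaine 10, whose phenoxide then displaces dimethyl sulfide from the benzylic carbon with inversion (O1–C2). The closest known reaction type is the base-mediated formal [4+1] annulation of o-quinone methides released from 2-(1-sulfonylalkyl)phenols with sulfur ylides, which gives trans-2,3-dihydrobenzofurans and has an enantioselective hydrogen-bond-donor-catalysed form for carbonyl-stabilised ylides; new here is enantiocontrol with a semi-stabilised benzylic ylide under a chiral ammonium salt. The dihydrofuran ring closes in the 5-exo-tet mode. C3 is set in the C–C bond formation, taken to be irreversible because it restores aromaticity: the catalyst, with its C9 hydroxyl hydrogen-bonded to the quinone methide oxygen and its ammonium centre paired with the developing phenoxide, is meant to cover one face so that the ylide reaches the Si face of the exocyclic carbon, which gives (3S). C2 is set relative to C3: the betaine that can hold aryl and methyl anti in the closure transition state cyclises faster, and the acidic benzylic sulfonium C–H lets the other diastereomer funnel into it, so the 2,3-trans ring should result. The step needs 1,4-addition at carbon, trans diastereoselectivity and face selectivity; aromatisation secures the first, the E geometry of 8 (methyl turned away from the carbonyl oxygen) and the anti closure secure the second, and only the third depends on the catalyst.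

**Step 6**
Reactants: 11 (2S,3S)-3-methyl-5,6-methylenedioxy-2-(3,4,5-trimethoxyphenyl)-2,3-dihydro-1-benzofuran
Product: 12 (2S,3S)-3-methyl-2-(3,4,5-trimethoxyphenyl)-2,3-dihydro-1-benzofuran-5,6-diol
Conditions: BCl3 (2.5 equiv), CH2Cl2, −78 → −20 °C; then MeOH, aq. NaHCO3
Reagents that add atoms: none
Why: Lewis-acid cleavage of the cyclic acetal, which BCl3 opens much faster than aryl methyl ethers at low temperature; the aryloxyborane and chloromethyl ether hydrolyse on work-up. C3 is untouched, and should the benzylic C2–O1 bond ionise it is expected to reclose to the more stable trans ring.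

**Step 7**
Reactants: 12 (2S,3S)-3-methyl-2-(3,4,5-trimethoxyphenyl)-2,3-dihydro-1-benzofuran-5,6-diol
Product: 13 (2S,3S)-3-methyl-2-(3,4,5-trimethoxyphenyl)-2,3-dihydro-1-benzofuran-5,6-dione
Conditions: Ag2O (3 equiv), Na2SO4, Et2O, 0 °C, dark; filtered through Celite and used at once
Reagents that add atoms: none
Why: Two-electron oxidation of a catechol to the o-quinone on a neutral, insoluble oxidant; the 4-alkoxy-o-quinone is a stabilised vinylogous ester, and the aprotic, base-free medium should prevent enolisation towards C3, so C3 keeps its configuration.

**Step 8**
Reactants: 13 (2S,3S)-3-methyl-2-(3,4,5-trimethoxyphenyl)-2,3-dihydro-1-benzofuran-5,6-dione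
Product: 14 (2S,3S,5S)-5-hydroxy-3-methyl-5-(prop-2-en-1-yl)-2-(3,4,5-trimethoxyphenyl)-2,3-dihydro-1-benzofuran-6(5H)-one
Conditions: allylSnBu3 (1.5 equiv), In(OTf)3 (20 mol%), 2,6-bis(4-isopropyl-4,5-dihydro-1,3-oxazol-2-yl)pyridine (22 mol%, the enantiomer that delivers 5S), 4 Å MS, CH2Cl2, −60 °C; aq. NaHCO3
Reagents that add atoms: allyltributylstannane, C=CC[Sn](CCCC)(CCCC)CCCC
Why: Proposed new method: Lewis-acid-promoted 1,2-addition of allylstannanes to one carbonyl of o-quinones and In(OTf)3–PyBox-catalysed enantioselective allylation of simple ketones are the closest known reaction types, and their combination on an o-quinone is new; the 1,2-dione should chelate the indium centre, and C5=O reacts because C6=O is deactivated as a vinylogous ester through O1. C5 is set by the ligand, which must direct the allyl group to the Re face of C5=O (the face of the C3 methyl group); C2 and C3 are too remote to help and may weakly oppose.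

**Step 9**
Reactants: 14 (2S,3S,5S)-5-hydroxy-3-methyl-5-(prop-2-en-1-yl)-2-(3,4,5-trimethoxyphenyl)-2,3-dihydro-1-benzofuran-6(5H)-one
Product: 15 (2S,3S,5S)-5-methoxy-3-methyl-5-(prop-2-en-1-yl)-2-(3,4,5-trimethoxyphenyl)-2,3-dihydro-1-benzofuran-6(5H)-one
Conditions: MeOTf (3 equiv), 2,6-di-tert-butyl-4-methylpyridine (4 equiv), CH2Cl2, 0 °C → rt
Reagents that add atoms: methyl trifluoromethanesulfonate, COS(=O)(=O)C(F)(F)F
Why: O-Alkylation of a hindered tertiary alcohol by a strong methylating agent buffered with a non-nucleophilic pyridine; no alkoxide is formed, which avoids anionic oxy-Cope, α-ketol and retro-allylation pathways, and no bond to C5 is broken, so its configuration is kept. The temperature stays at or below ambient because the allyl dienone can undergo thermal [3,3] shifts.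

## Compound list

1 | sesamol (1,3-benzodioxol-5-ol) | Oc1ccc2OCOc2c1 | starting material
2 | 1-(6-hydroxy-1,3-benzodioxol-5-yl)ethan-1-one | CC(=O)c1cc2OCOc2cc1O | intermediate
3 | rac-6-(1-hydroxyethyl)-1,3-benzodioxol-5-ol | CC(O)c1cc2OCOc2cc1O | intermediate
4 | rac-6-[1-(4-methylbenzenesulfonyl)ethyl]-1,3-benzodioxol-5-ol | CC(c1cc2OCOc2cc1O)S(=O)(=O)c1ccc(C)cc1 | intermediate
5 | 3,4,5-trimethoxybenzyl bromide | COc1cc(CBr)cc(OC)c1OC | starting material
6 | dimethyl sulfide | CSC | starting material
7 | dimethyl(3,4,5-trimethoxybenzyl)sulfonium bromide | C[S+](C)Cc1cc(OC)c(OC)c(OC)c1.[Br-] | intermediate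
8 | (E)-6-ethylidene-1,3-benzodioxol-5(6H)-one | C/C=C1\C=C2OCOC2=CC1=O | intermediate
9 | dimethylsulfonium (3,4,5-trimethoxyphenyl)methanide | C[S+](C)[CH-]c1cc(OC)c(OC)c(OC)c1 | intermediate
10 | dimethyl[(1R,2S)-2-(6-oxido-1,3-benzodioxol-5-yl)-1-(3,4,5-trimethoxyphenyl)propyl]sulfonium | C[S+](C)[C@@H](c1cc(OC)c(OC)c(OC)c1)[C@@H](C)c1cc2OCOc2cc1[O-] | intermediate
11 | (2S,3S)-3-methyl-5,6-methylenedioxy-2-(3,4,5-trimethoxyphenyl)-2,3-dihydro-1-benzofuran | c12cc3OCOc3cc1O[C@H](c1cc(OC)c(OC)c(OC)c1)[C@H]2C | intermediate
12 | (2S,3S)-3-methyl-2-(3,4,5-trimethoxyphenyl)-2,3-dihydro-1-benzofuran-5,6-diol | c12cc(O)c(O)cc1O[C@H](c1cc(OC)c(OC)c(OC)c1)[C@H]2C | intermediate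
13 | (2S,3S)-3-methyl-2-(3,4,5-trimethoxyphenyl)-2,3-dihydro-1-benzofuran-5,6-dione | O=C1C=C2C(=CC1=O)O[C@H](c1cc(OC)c(OC)c(OC)c1)[C@H]2C | intermediate
14 | (2S,3S,5S)-5-hydroxy-3-methyl-5-(prop-2-en-1-yl)-2-(3,4,5-trimethoxyphenyl)-2,3-dihydro-1-benzofuran-6(5H)-one | C=CC[C@]1(O)C=C2C(=CC1=O)O[C@H](c1cc(OC)c(OC)c(OC)c1)[C@H]2C | intermediate
15 | (2S,3S,5S)-5-methoxy-3-methyl-5-(prop-2-en-1-yl)-2-(3,4,5-trimethoxyphenyl)-2,3-dihydro-1-benzofuran-6(5H)-one | C=CC[C@]1(OC)C=C2C(=CC1=O)O[C@H](c1cc(OC)c(OC)c(OC)c1)[C@H]2C | target

## Step count and least certain steps

Total: 9 steps. Longest linear sequence: 8 steps (1, 2, 3, 5, 6, 7, 8, 9) from sesamol; step 4 is a one-step side branch.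

**Step 5 (key step).** The most likely failure is poor facial selectivity. Neither the ylide nor the quinone methide is an anion, so the chiral cation can act only through hydrogen bonding and pairing with a charge that develops in the transition state, and an uncatalysed background addition may compete. Further risks are tautomerisation of the quinone methide to the vinylphenol before the ylide arrives, sigmatropic rearrangement of the ylide, and O-benzylation of the phenoxide of 4 by the sulfonium salt; all are countered by low temperature and slow release from the solid base. The fallback sets out from 4 and 7 and uses known chemistry. The annulation is run with Cs2CO3 in CH2Cl2 at room temperature without the chiral salt, which should give racemic trans-3-methyl-5,6-methylenedioxy-2-(3,4,5-trimethoxyphenyl)-2,3-dihydro-1-benzofuran F1. The enantiomers are then separated by preparative chromatography on a cellulose tris(3,5-dimethylphenylcarbamate) phase, and the (2S,3S)-enantiomer rejoins the route as 11.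

**Step 8.** Facial selectivity at C5 may be insufficient, because the catalyst was developed for simple ketones and now meets a chelating, redox-active dione whose own slight bias probably points to the wrong face. The Lewis acid may also promote enolisation of the quinone towards C3, which would erode the C3 configuration and lead on to an aromatic benzofuran. The fallback sets out from 13 and uses known chemistry: allyltributylstannane with BF3·OEt2 in CH2Cl2 at −78 °C, without ligand. This should give 14 together with its C5 epimer, (2S,3S,5R)-5-hydroxy-3-methyl-5-(prop-2-en-1-yl)-2-(3,4,5-trimethoxyphenyl)-2,3-dihydro-1-benzofuran-6(5H)-one F2. The two are diastereomers and are separated by chromatography, and the route is rejoined at 14.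

**Step 6.** The boron Lewis acid may also remove the central methoxy group of the trimethoxyphenyl ring, or ionise the benzylic C2–O1 bond with ring opening. The fallback sets out from 11 and replaces Lewis-acid cleavage by oxidation at the acetal carbon. Pb(OAc)4 in benzene at 50 °C should give (2S,3S)-5,6-(acetoxymethylenedioxy)-3-methyl-2-(3,4,5-trimethoxyphenyl)-2,3-dihydro-1-benzofuran F3 (both epimers at the acetal carbon). Aqueous acetic acid in THF then hydrolyses F3 through the catechol monoformate to 12, where the route is rejoined.

**Step 9.** Alkylation of the hindered, electron-poor tertiary hydroxyl may be slow. Competing methylation at the vinylogous-ester carbonyl oxygen would create a cation next to C5 and could trigger an allyl shift or aromatisation. The fallback sets out from 13 and never liberates the alcohol. The allylation of step 8 is run as before but not worked up; its primary product, (2S,3S,5S)-3-methyl-5-(prop-2-en-1-yl)-5-(tributylstannyloxy)-2-(3,4,5-trimethoxyphenyl)-2,3-dihydro-1-benzofuran-6(5H)-one F4, is a more nucleophilic tin alkoxide. It is methylated in the same flask by adding MeOTf and the hindered pyridine at −60 °C and warming to 0 °C, which rejoins the route at 15.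

## Further compounds

F1 | step 5 | racemic trans-3-methyl-5,6-methylenedioxy-2-(3,4,5-trimethoxyphenyl)-2,3-dihydro-1-benzofuran (1:1 mixture of the 2S,3S and 2R,3R enantiomers) | c12cc3OCOc3cc1O[C@H](c1cc(OC)c(OC)c(OC)c1)[C@H]2C.c12cc3OCOc3cc1O[C@@H](c1cc(OC)c(OC)c(OC)c1)[C@@H]2C
F2 | step 8 | (2S,3S,5R)-5-hydroxy-3-methyl-5-(prop-2-en-1-yl)-2-(3,4,5-trimethoxyphenyl)-2,3-dihydro-1-benzofuran-6(5H)-one | C=CC[C@@]1(O)C=C2C(=CC1=O)O[C@H](c1cc(OC)c(OC)c(OC)c1)[C@H]2C
F3 | step 6 | (2S,3S)-5,6-(acetoxymethylenedioxy)-3-methyl-2-(3,4,5-trimethoxyphenyl)-2,3-dihydro-1-benzofuran (both epimers at the acetal carbon) | CC(=O)OC1Oc2cc3O[C@H](c4cc(OC)c(OC)c(OC)c4)[C@@H](C)c3cc2O1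
F4 | step 9 | (2S,3S,5S)-3-methyl-5-(prop-2-en-1-yl)-5-(tributylstannyloxy)-2-(3,4,5-trimethoxyphenyl)-2,3-dihydro-1-benzofuran-6(5H)-one | C=CC[C@]1(O[Sn](CCCC)(CCCC)CCCC)C=C2C(=CC1=O)O[C@H](c1cc(OC)c(OC)c(OC)c1)[C@H]2C
A1 | alternative 1 | (S)-6-allyl-4-[(1S,2S)-1-(tert-butyldimethylsilyloxy)-1-(3,4,5-trimethoxyphenyl)propan-2-yl]-3-ethoxy-6-methoxycyclohexa-2,4-dien-1-one | C=CC[C@]1(OC)C=C([C@H](C)[C@H](O[Si](C)(C)C(C)(C)C)c2cc(OC)c(OC)c(OC)c2)C(OCC)=CC1=O
A2 | alternative 1 | ethoxyethyne | C#COCC
A3 | alternative 2 | (2S,3S,3aR)-3a-allyl-5-methoxy-3-methyl-2-(3,4,5-trimethoxyphenyl)-3,3a-dihydro-1-benzofuran-6(2H)-one | C=CC[C@@]12C=C(OC)C(=O)C=C1O[C@H](c1cc(OC)c(OC)c(OC)c1)[C@H]2C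
A4 | alternative 2 | (E)-isoelemicin, 1,2,3-trimethoxy-5-[(E)-prop-1-enyl]benzene | C/C=C/c1cc(OC)c(OC)c(OC)c1
A5 | alternative 3 | methyl (2S,3S)-trans-5,6-methylenedioxy-2-(3,4,5-trimethoxyphenyl)-2,3-dihydro-1-benzofuran-3-carboxylate | c12cc3OCOc3cc1O[C@H](c1cc(OC)c(OC)c(OC)c1)[C@H]2C(=O)OC
A6 | alternative 3 | methyl 2-diazo-2-[6-(3,4,5-trimethoxybenzyloxy)-1,3-benzodioxol-5-yl]acetate | COC(=O)C(=[N+]=[N-])c1cc2OCOc2cc1OCc1cc(OC)c(OC)c(OC)c1
A7 | alternative 3 | Rh2(S-DOSP)4, dirhodium tetrakis[(S)-1-(4-dodecylphenylsulfonyl)prolinate] | CCCCCCCCCCCCc1ccc(cc1)S(=O)(=O)N1CCC[C@H]1C(=O)[O-].CCCCCCCCCCCCc1ccc(cc1)S(=O)(=O)N1CCC[C@H]1C(=O)[O-].CCCCCCCCCCCCc1ccc(cc1)S(=O)(=O)N1CCC[C@H]1C(=O)[O-].CCCCCCCCCCCCc1ccc(cc1)S(=O)(=O)N1CCC[C@H]1C(=O)[O-].[Rh+2].[Rh+2]
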